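**Retrosynthetic overview**
- Late functional-group changes are removed first: acetate methanolysis, Weitz–Scheffer epoxidation of ring C, peracid epoxidation of ring D, Luche reduction at C4' and two phenol-directed chlorinations lead back to a cage bis-enone phenol.
- Key disconnection: the aryl–C(sp3) bond C8–C1'. Breaking it and rearomatising ring D (its C4' oxygen lies para to C1', so ring D is a masked 4-naphthol) gives an achiral 8-bromo spiroketal bis-naphthol of the palmarumycin type, an easier skeleton that is built first and then converted into the target skeleton.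
- Enabling feature: the spiro ketal carbon C1 is bonded through its two oxygens to both peri carbons C1' and C8' of the lower naphthalene. These carbons are therefore enantiotopic (the mirror plane is the plane of rings A and C), each lies 1,5 to C8, and each is para to a naphthol oxygen (C4'–OH, C5'–OH).
- The spiroketal comes from 5-methoxy-1-tetralone and naphthalene-1,8-diol by ketalization, peri-dibromination and hydroxylation of the lower unit, C8 bromination, benzylic oxidation and dehydrogenation.
- Ring order: dioxine ring (step 1), five-membered oxygen-bridged ring that closes the cage (step 8), oxirane on ring D (step 14), oxirane on ring C (step 15).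

Key step: step 8

Numbering used in the names: upper unit = naphthalenone with spiro carbon C1, C2/C3, carbonyl carbon C4, oxygenated C5, C6, C8 (ring A benzenoid, ring C carbocyclic). Lower unit = naphthalene bonded to C1 through the oxygens on C1' and C8', with C4' and C5' para to these oxygens (ring B benzenoid in the cage, ring D carrying C1'–C4').

Remark: which antipode of KenPhos gives 13 and not its mirror image cannot be predicted; it is chosen by trial.

**Step 1**
Reactants: 1 5-methoxy-1-tetralone; 2 naphthalene-1,8-diol
Product: 3 spiroketal of 1 and 2 (5'-methoxy-3',4'-dihydro-2'H-spiro[naphtho[1,8-de][1,3]dioxine-2,1'-naphthalene])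
Conditions: TsOH·H2O (cat.), PhMe, reflux, Dean–Stark
Reagents that add atoms: none
Why: Acid-catalysed ketalization with azeotropic removal of water, where the six-membered naphthodioxine ketal is the thermodynamic sink and no stereocentre arises because the spiro carbon carries two identical arms.

**Step 2**
Reactants: 3 spiroketal
Product: 4 4',5'-dibromo spiroketal
Conditions: NBS (2.05 equiv), DMF, −20 °C → 0 °C, dark
Reagents that add atoms: N-bromosuccinimide O=C1CCC(=O)N1Br
Why: Electrophilic aromatic bromination, in which the naphthalene positions para to the two ketal oxygens (C4', C5') should be far more nucleophilic than the anisole ring, so that two equivalents stop at the peri-dibromide.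

**Step 3**
Reactants: 4 4',5'-dibromo spiroketal
Product: 7 4',5'-dihydroxy spiroketal, via dilithio arene 5 (not isolated), via bis-boronate 6 (not isolated)
Conditions: t-BuLi (4.4 equiv), THF, −78 °C; B(OMe)3, −78 °C → rt; H2O2 (30% aq), NaOH, 0 °C
Reagents that add atoms: tert-butyllithium [Li]C(C)(C)C (lithium of 5 only); trimethyl borate COB(OC)OC (boron of 6 only); hydrogen peroxide OO (the two phenolic oxygens of 7)
Why: Double bromine–lithium exchange, borylation and boronate oxidation (C–B to C–O with retention) should replace both bromines by hydroxyl without touching ketal or methyl ether.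

**Step 4**
Reactants: 7 4',5'-dihydroxy spiroketal
Product: 8 4',5'-diacetoxy spiroketal
Conditions: Ac2O, pyridine, DMAP (cat.), CH2Cl2, 0 °C (crude 7 kept under argon)
Reagents that add atoms: acetic anhydride CC(=O)OC(C)=O
Why: Acetylation protects the air-sensitive bis-naphthol and deactivates the lower naphthalene towards the electrophile and oxidants of the next three steps.

**Step 5**
Reactants: 8 4',5'-diacetoxy spiroketal
Product: 9 8-bromo-4',5'-diacetoxy spiroketal
Conditions: NBS (1.05 equiv), MeCN, 0 °C → rt, dark
Reagents that add atoms: N-bromosuccinimide O=C1CCC(=O)N1Br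
Why: Electrophilic aromatic bromination para to the methoxy group of ring A (C8), which should now be the most electron-rich free position because the lower ring carries two acyloxy groups.

**Step 6**
Reactants: 9 8-bromo-4',5'-diacetoxy spiroketal
Product: 10 8-bromo-4-oxo-4',5'-diacetoxy spiroketal
Conditions: CrO3 (5 mol %), t-BuOOH (70% aq), CH2Cl2, rt
Reagents that add atoms: tert-butyl hydroperoxide CC(C)(C)OO
Why: Chromium-catalysed benzylic oxidation at the only benzylic methylene (C4, activated by the ortho methoxy group) should give the aryl ketone.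

**Step 7**
Reactants: 10 8-bromo-4-oxo-4',5'-diacetoxy spiroketal
Product: 11 8-bromo-5-methoxy-4-oxo-2,3-didehydro spiroketal 4',5'-diacetate (quinone-monoketal enone)
Conditions: IBX (2.5 equiv), DMSO/PhMe, 75 °C
Reagents that add atoms: none
Why: IBX dehydrogenation of the ketone to the enone, which cannot go on to a naphthol because the spiro carbon C1 is quaternary.

**Step 8**
Reactants: 11 enone diacetate
Product: 13 cage bis-enone phenol (C8–C1' bond formed; 5-OMe; 5'-OH; C4 and C4' carbonyls; C2=C3 and C2'=C3'; configuration at C1 and C1' as in 22), via bis-naphthol 12 (not isolated)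
Conditions: K2CO3 (0.2 equiv), MeOH/THF, 0 °C, then evaporation under Ar; Pd2(dba)3 (2.5 mol %), KenPhos (7.5 mol %, whichever enantiomer gives 13), Cs2CO3, PhMe/1,4-dioxane, 80 °C
Reagents that add atoms: none
Why: Proposed new method: after methanolysis of the two aryl acetates, zerovalent palladium should insert into the C8–Br bond; the aryl–palladium unit, held by the spiro centre above the plane of the lower naphthalene, should be attacked by the ipso carbon C1' para to a naphtholate oxygen (C-palladation of the phenolate, six-membered palladacycle), and C(sp2)–C(sp3) reductive elimination should give the dienone and return the catalyst. The closest known reactions are the palladium-catalysed intramolecular arylative dearomatization of para-substituted phenols and naphthols, including enantioselective versions with KenPhos-type ligands, and palladium-catalysed desymmetrizing arylations of prochiral bis-nucleophiles. The one ring closed is the five-membered ring C1–C8a–C8–C1'–O, which completes the oxygen-bridged bicyclo[3.2.1] cage; it forms in a 5-exo-trig sense by ipso attack on the C1'=C2' bond. The new quaternary centre C1' and the spiro carbon C1, which becomes stereogenic in the same event, are set together by the chiral ligand, which chooses between the two enantiotopic naphtholate rings of the mirror-symmetric 12; their relative configuration is fixed by the one-atom oxygen bridge. The step needs enantiotopic-group selectivity (ligand control), C- over O-arylation (the phenolate oxygens lie para across the ring, out of reach of C8) and site selectivity (only C1' and C8' are at five-membered-ring distance from C8). The C5' naphthol that is left over is the handle for the following steps.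

**Step 9**
Reactants: 13 cage bis-enone phenol
Product: 14 6'-chloro cage bis-enone phenol
Conditions: NCS (1.05 equiv), i-Pr2NH (10 mol %), CH2Cl2, 0 °C
Reagents that add atoms: N-chlorosuccinimide O=C1CCC(=O)N1Cl
Why: Electrophilic chlorination ortho to the only free phenol (C5'–OH, whose para position carries the ketal oxygen), the anisole ring A being deactivated by its ketone.

**Step 10**
Reactants: 14 6'-chloro cage bis-enone phenol
Product: 15 5'-O-acetyl-6'-chloro cage bis-enone
Conditions: Ac2O, Et3N, DMAP (cat.), CH2Cl2, 0 °C
Reagents that add atoms: acetic anhydride CC(=O)OC(C)=O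
Why: O-Acetylation of the C5' phenol installs the relay group and keeps the C4' carbonyl free of a deactivating peri phenolate.

**Step 11**
Reactants: 15 5'-O-acetyl-6'-chloro cage bis-enone
Product: 16 5-hydroxy-5'-O-acetyl-6'-chloro cage bis-enone
Conditions: BCl3 (2 equiv), CH2Cl2, −78 °C → −40 °C; aq NaHCO3
Reagents that add atoms: none
Why: BCl3 demethylation assisted by chelation to the peri C4 carbonyl, at a stage where the C1' cation is destabilised by the conjugated C4' carbonyl so that ketal and acetate should survive.

**Step 12**
Reactants: 16 5-hydroxy-5'-O-acetyl-6'-chloro cage bis-enone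
Product: 17 6,6'-dichloro-5-hydroxy-5'-O-acetyl cage bis-enone
Conditions: NCS (1.1 equiv), i-Pr2NH (10 mol %), CH2Cl2, rt
Reagents that add atoms: N-chlorosuccinimide O=C1CCC(=O)N1Cl
Why: Electrophilic chlorination ortho to the freed C5 phenol (its para position C8 is substituted), ring B being deactivated as its acetate.

**Step 13**
Reactants: 17 6,6'-dichloro-5-hydroxy-5'-O-acetyl cage bis-enone
Product: 19 4'-acetoxy-5'-hydroxy cage enone (C4'–O on the face of the C8–C1' bond and anti to the bridging oxygen), via carbinol 18 (not isolated)
Conditions: NaBH4 (1.2 equiv), CeCl3·7H2O, THF/MeOH (10:1), −78 °C; AcOH; then Et3N, CH2Cl2, rt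
Reagents that add atoms: none
Why: Luche 1,2-reduction in which the upper carbonyl is switched off as the vinylogous carboxylate of the acidic C5 chlorophenolate; hydride should add to C4' from the face of the bridging oxygen, anti to the pseudo-axial aryl substituent on C1' (steric and 4-alkoxy-dienone bias), which sets C4'; base then drives the 1,5 O-to-O acetyl shift across the peri positions to the more stable alkyl acetate and phenol.

**Step 14**
Reactants: 19 4'-acetoxy-5'-hydroxy cage enone
Product: 20 2',3'-epoxide of 19 (oxirane oxygen syn to the bridging oxygen and anti to the 4'-acetate)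
Conditions: mCPBA (3 equiv), NaHCO3, CH2Cl2, 0 °C → rt
Reagents that add atoms: 3-chloroperbenzoic acid OOC(=O)c1cccc(Cl)c1
Why: Prilezhaev epoxidation of the only non-conjugated alkene from the convex face, anti to both the pseudo-axial C4' acetate and the aryl bridge on C1', which sets C2' and C3'; the enone is inert to the peracid.

**Step 15**
Reactants: 20 2',3'-epoxy-4'-acetoxy cage enone
Product: 22 target CNP0289684.3, via acetate 21 (not isolated)
Conditions: t-BuOOH (in decane), TBD, CH2Cl2, 0 °C; then K2CO3, MeOH, 0 °C
Reagents that add atoms: tert-butyl hydroperoxide CC(C)(C)OO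
Why: Weitz–Scheffer nucleophilic epoxidation of the quinone-monoketal enone, in which the peroxide anion should add to C2 anti to the pseudo-axial aryloxy oxygen on C1 (ring B blocks that face) and so set C2 and C3 syn to the bridging oxygen; mild methanolysis, helped by the neighbouring C5' phenolate, then removes the acetate.

**Compound list**
1 | 5-methoxy-3,4-dihydronaphthalen-1(2H)-one | COc1cccc2C(=O)CCCc12 | starting material
2 | naphthalene-1,8-diol | Oc1cccc2cccc(O)c12 | starting material
3 | 5'-methoxy-3',4'-dihydro-2'H-spiro[naphtho[1,8-de][1,3]dioxine-2,1'-naphthalene] (achiral) | COc1cccc2c1CCCC23Oc4cccc5cccc(O3)c45 | intermediate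
4 | 4',5'-dibromo derivative of 3 (bromines para to the ketal oxygens) | COc1cccc2c1CCCC23Oc4ccc(Br)c5c(Br)ccc(O3)c45 | intermediate
5 | 4',5'-dilithio derivative of 3 | COc1cccc2c1CCCC23Oc4ccc([Li])c5c([Li])ccc(O3)c45 | intermediate
6 | 4',5'-bis(dimethoxyboryl) derivative of 3 | COc1cccc2c1CCCC23Oc4ccc(B(OC)OC)c5c(B(OC)OC)ccc(O3)c45 | intermediate
7 | 4',5'-dihydroxy derivative of 3 | COc1cccc2c1CCCC23Oc4ccc(O)c5c(O)ccc(O3)c45 | intermediate
8 | 4',5'-diacetoxy derivative of 3 | COc1cccc2c1CCCC23Oc4ccc(OC(C)=O)c5c(OC(C)=O)ccc(O3)c45 | intermediate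
9 | 8-bromo-4',5'-diacetoxy spiroketal (bromine para to OMe, peri to the spiro carbon) | COc1ccc(Br)c2c1CCCC23Oc4ccc(OC(C)=O)c5c(OC(C)=O)ccc(O3)c45 | intermediate
10 | 8-bromo-4-oxo-4',5'-diacetoxy spiroketal | COc1ccc(Br)c2c1C(=O)CCC23Oc4ccc(OC(C)=O)c5c(OC(C)=O)ccc(O3)c45 | intermediate
11 | 8-bromo-5-methoxy-4-oxo-2,3-didehydro spiroketal 4',5'-diacetate (achiral enone) | COc1ccc(Br)c2c1C(=O)C=CC23Oc4ccc(OC(C)=O)c5c(OC(C)=O)ccc(O3)c45 | intermediate
12 | 8-bromo-5-methoxy-4-oxo-2,3-didehydro spiroketal 4',5'-diol (mirror-symmetric bis-naphthol) | COc1ccc(Br)c2c1C(=O)C=CC23Oc4ccc(O)c5c(O)ccc(O3)c45 | intermediate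
13 | cage bis-enone phenol: C8–C1' bonded, 5-OMe, 5'-OH, C4 and C4' ketones, C2=C3 and C2'=C3'; C1 and C1' as in 22 | O=C1c2c(OC)ccc3c2[C@@]2(Oc4ccc(O)c5c4[C@]3(O2)C=CC5=O)C=C1 | intermediate
14 | 6'-chloro derivative of 13 | O=C1c2c(OC)ccc3c2[C@@]2(Oc4cc(Cl)c(O)c5c4[C@]3(O2)C=CC5=O)C=C1 | intermediate
15 | 5'-O-acetate of 14 | O=C1c2c(OC)ccc3c2[C@@]2(Oc4cc(Cl)c(OC(C)=O)c5c4[C@]3(O2)C=CC5=O)C=C1 | intermediate
16 | 5-O-demethyl derivative of 15 (free C5 phenol) | O=C1c2c(O)ccc3c2[C@@]2(Oc4cc(Cl)c(OC(C)=O)c5c4[C@]3(O2)C=CC5=O)C=C1 | intermediate
17 | 6-chloro derivative of 16 (6,6'-dichloride) | O=C1c2c(O)c(Cl)cc3c2[C@@]2(Oc4cc(Cl)c(OC(C)=O)c5c4[C@]3(O2)C=CC5=O)C=C1 | intermediate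
18 | C4' carbinol of 17, 5'-acetate retained; 4'-OH on the face of the C8–C1' bond | O=C1c2c(O)c(Cl)cc3c2[C@@]2(Oc4cc(Cl)c(OC(C)=O)c5c4[C@]3(O2)C=C[C@H]5O)C=C1 | intermediate
19 | 4'-O-acetate with free 5'-OH (acetyl shifted from O5' to O4') | O=C1c2c(O)c(Cl)cc3c2[C@@]2(Oc4cc(Cl)c(O)c5c4[C@]3(O2)C=C[C@H]5OC(C)=O)C=C1 | intermediate
20 | 2',3'-epoxide of 19; oxirane oxygen syn to the bridging oxygen, trans to the 4'-acetate | O=C1c2c(O)c(Cl)cc3c2[C@@]2(Oc4cc(Cl)c(O)c5c4[C@]3(O2)[C@@H]2O[C@@H]2[C@H]5OC(C)=O)C=C1 | intermediate
21 | 2,3:2',3'-bis-epoxide 4'-acetate; both oxirane oxygens syn to the bridging oxygen | O=C1c2c(O)c(Cl)cc3c2[C@@]2(Oc4cc(Cl)c(O)c5c4[C@]3(O2)[C@@H]2O[C@@H]2[C@H]5OC(C)=O)[C@@H]2O[C@H]12 | intermediate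
22 | CNP0289684.3: 6,6'-dichloro bis-epoxide with C4 ketone, C4' alcohol (trans to the 2',3'-oxirane) and 5,5'-phenols | O=C1c2c(O)c(Cl)cc3c2[C@@]2(Oc4cc(Cl)c(O)c5c4[C@]3(O2)[C@@H]2O[C@@H]2[C@H]5O)[C@@H]2O[C@H]12 | target

**Step count and risks**
Total steps: 15. Longest linear sequence: 15 (from 1; 2 enters in step 1).

Steps most likely to fail:

1. Step 8 (Proposed new method). Oxidative addition at the hindered, electron-rich C8–Br bond may be slow and lead to protodebromination, and the ligand may not discriminate well enough between the two enantiotopic naphtholate rings. The fallback uses known oxidative phenol–arene coupling and needs no halide. It sets out from 8: benzylic oxidation (CrO3, t-BuOOH) should give the des-bromo ketone F1; IBX the des-bromo enone F2; K2CO3 in MeOH the des-bromo bis-naphthol F3. PhI(OCOCF3)2 in (CF3)2CHOH at −20 °C should oxidise one naphthol, and the cation at C1' should be trapped by C8, which is para to the methoxy group; this gives racemic cage phenol, that is 13 together with its enantiomer F4. Preparative HPLC on a chiral stationary phase separates them, and the route is rejoined at 13.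

2. Step 13. Hydride may also attack the upper carbonyl if the phenolate does not deactivate it enough, giving mixtures of mono- and bis-reduced material. The fallback sets out from 17: an excess of NaBH4 with CeCl3·7H2O at 0 °C reduces both carbonyls on purpose. The acetyl shift then masks only the lower carbinol, giving the upper-carbinol 4'-acetate F5 (either configuration at C4). MnO2 in CH2Cl2 re-oxidises the one free allylic, benzylic alcohol, and the route is rejoined at 19.

3. Step 14. The alkene is deactivated by two allylic oxygens, so the peracid may react slowly; this gives time for oxidation of the free phenols and for acid-induced ionisation of the C1'–O bond. The fallback sets out from 19: Ac2O and pyridine give the triacetate F6, in which both phenols are masked. Epoxidation with mCPBA (or buffered CF3CO3H) should then give the epoxy triacetate F7 from the same convex face. NH4OAc in aqueous MeOH cleaves the two aryl acetates selectively, and the route is rejoined at 20.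

**Further compounds**
F1 | step 8 | des-bromo 4-oxo-4',5'-diacetoxy spiroketal | COc1cccc2c1C(=O)CCC23Oc4ccc(OC(C)=O)c5c(OC(C)=O)ccc(O3)c45
F2 | step 8 | des-bromo enone 4',5'-diacetate | COc1cccc2c1C(=O)C=CC23Oc4ccc(OC(C)=O)c5c(OC(C)=O)ccc(O3)c45
F3 | step 8 | des-bromo enone 4',5'-diol | COc1cccc2c1C(=O)C=CC23Oc4ccc(O)c5c(O)ccc(O3)c45
F4 | step 8 | enantiomer of 13 | O=C1c2c(OC)ccc3c2[C@]2(Oc4ccc(O)c5c4[C@@]3(O2)C=CC5=O)C=C1
F5 | step 13 | 4-hydroxy analogue of 19 (upper carbinol, C4 unspecified) | OC1c2c(O)c(Cl)cc3c2[C@@]2(Oc4cc(Cl)c(O)c5c4[C@]3(O2)C=C[C@H]5OC(C)=O)C=C1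
F6 | step 14 | 5,5',4'-tri-O-acetate of 19 | O=C1c2c(OC(C)=O)c(Cl)cc3c2[C@@]2(Oc4cc(Cl)c(OC(C)=O)c5c4[C@]3(O2)C=C[C@H]5OC(C)=O)C=C1
F7 | step 14 | 2',3'-epoxide of F6 | O=C1c2c(OC(C)=O)c(Cl)cc3c2[C@@]2(Oc4cc(Cl)c(OC(C)=O)c5c4[C@]3(O2)[C@@H]2O[C@@H]2[C@H]5OC(C)=O)C=C1
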